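**Plan**
- Retrosynthesis: the TBS ether and a dioxolane (masking the ketone) come off last. Each furan-2,5-dione ring is then cut at both C(sp2)–C(=O) bonds and at the ring C–O bond, so each ring becomes a dialkyl alkyne + CO2 + CO and the bis-anhydride collapses to a linear 1,5-diyne.
- Enabling feature: both rings are tetrasubstituted maleic anhydrides whose C3=C4 carbons carry only sp3-carbon substituents and whose two C=O carbons have the same oxidation level. C3/C4 of each ring are therefore the two carbons of a triple bond, and the orientation of CO2/CO uptake is irrelevant.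
- The diyne is cut at C(sp)–CH2 (acetylide + 1,2-epoxyhexane), at the triple bond next to the stereocentre (aldehyde to alkyne homologation) and at the stereocentre–CH2 bond (enolate alkylation with a 4-silyloxybut-2-ynyl bromide).
- Forward: alkylate the heptanoyl chain, turn its carbonyl into the alkyne, add the C6 unit, form both anhydride rings together in one operation, then deprotect in acid.
- Stereochemistry: the single (R) centre comes from an (S)-4-benzyloxazolidinone-directed alkylation. It is carried as a non-acidic propargylic C–H centre until the rings exist, and every later step is neutral or acidic.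

Key step: step 11

Remark 1: the target is made in the form drawn (both rings closed, free CH2OH); 2,3-dialkylmaleic acids close to the anhydride spontaneously in acid, so the last step is run and worked up at low pH.
Remark 2: racemic 1,2-epoxyhexane is used because its carbinol carbon becomes the ketone; 14 is therefore a pair of epimers at that carbon.

**Step 1**
Reactants: 1 but-2-yne-1,4-diol
Product: 2 4-{[tert-butyl(dimethyl)silyl]oxy}but-2-yn-1-ol
Conditions: TBSCl (1 equiv), imidazole, 1 (3 equiv), DMF, 0 °C to rt
Reagents that add atoms: tert-butyldimethylsilyl chloride, CC(C)(C)[Si](C)(C)Cl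
Why: Imidazole-promoted silylation of one of two equivalent primary hydroxyls (statistical monoprotection of a symmetric diol); the excess of cheap diol should keep the bis-silyl ether low.

**Step 2**
Reactants: 2 4-{[tert-butyl(dimethyl)silyl]oxy}but-2-yn-1-ol
Product: 3 [(4-bromobut-2-yn-1-yl)oxy](tert-butyl)dimethylsilane
Conditions: CBr4, PPh3, CH2Cl2, 0 °C
Reagents that add atoms: carbon tetrabromide, BrC(Br)(Br)Br
Why: Appel bromination converts the primary propargylic alcohol into the bromide under neutral conditions that leave the silyl ether untouched.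

**Step 3**
Reactants: 4 (S)-4-benzyl-1,3-oxazolidin-2-one; 5 heptanoyl chloride
Product: 6 (S)-4-benzyl-3-heptanoyl-1,3-oxazolidin-2-one
Conditions: Et3N, DMAP (cat.), CH2Cl2, 0 °C to rt
Reagents that add atoms: none
Why: DMAP-catalysed N-acylation of the oxazolidinone by the acid chloride, with Et3N as HCl scavenger, gives the Evans imide.

**Step 4**
Reactants: 6 (S)-4-benzyl-3-heptanoyl-1,3-oxazolidin-2-one; 3 [(4-bromobut-2-yn-1-yl)oxy](tert-butyl)dimethylsilane
Product: 8 (4S)-4-benzyl-3-[(2R)-2-pentyl-6-{[tert-butyl(dimethyl)silyl]oxy}hex-4-ynoyl]-1,3-oxazolidin-2-one, via sodium Z-enolate 7 (not isolated)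
Conditions: NaHMDS, THF, −78 °C; then 3 (2 equiv), −78 to −40 °C
Reagents that add atoms: none
Why: Evans asymmetric alkylation: the sodium-chelated Z-enolate reacts with the activated propargylic bromide (SN2) on the face opposite the C4 benzyl group, which should set the new centre as (R).

**Step 5**
Reactants: 8 (4S)-4-benzyl-3-[(2R)-2-pentyl-6-{[tert-butyl(dimethyl)silyl]oxy}hex-4-ynoyl]-1,3-oxazolidin-2-one
Product: 9 (2R)-2-pentyl-6-{[tert-butyl(dimethyl)silyl]oxy}hex-4-yn-1-ol
Conditions: LiBH4, H2O (1 equiv), Et2O, 0 °C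
Reagents that add atoms: none
Why: LiBH4 reduces the exocyclic imide carbonyl selectively (reductive removal of the Evans auxiliary), giving the primary alcohol without touching the stereocentre, the triple bond or the silyl ether and returning the auxiliary.

**Step 6**
Reactants: 9 (2R)-2-pentyl-6-{[tert-butyl(dimethyl)silyl]oxy}hex-4-yn-1-ol
Product: 10 (2R)-2-pentyl-6-{[tert-butyl(dimethyl)silyl]oxy}hex-4-ynal
Conditions: DMP, CH2Cl2, 0 °C to rt
Reagents that add atoms: none
Why: Dess–Martin oxidation stops at the aldehyde under non-basic conditions, so the α-stereocentre should not epimerise.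

**Step 7**
Reactants: 10 (2R)-2-pentyl-6-{[tert-butyl(dimethyl)silyl]oxy}hex-4-ynal
Product: 11 tert-butyldimethyl{[(5R)-5-pentylhepta-2,6-diyn-1-yl]oxy}silane
Conditions: dimethyl (1-diazo-2-oxopropyl)phosphonate, K2CO3, MeOH, 0 °C to rt
Reagents that add atoms: dimethyl (1-diazo-2-oxopropyl)phosphonate, CC(=O)C(=[N+]=[N-])P(=O)(OC)OC
Why: Seyferth–Gilbert homologation in the Ohira–Bestmann form turns the aldehyde into the terminal alkyne with one added carbon under mild K2CO3/MeOH conditions, where homologation should outrun enolisation of the α-branched aldehyde.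

**Step 8**
Reactants: 11 tert-butyldimethyl{[(5R)-5-pentylhepta-2,6-diyn-1-yl]oxy}silane; 12 1,2-epoxyhexane (2-butyloxirane, racemic)
Product: 14 (5R)-1-{[tert-butyl(dimethyl)silyl]oxy}-5-pentyltrideca-2,6-diyn-9-ol (both C9 epimers), via lithium acetylide 13 (not isolated)
Conditions: n-BuLi, THF, −78 °C; BF3·OEt2; then 12, −78 °C
Reagents that add atoms: none
Why: Yamaguchi–Hirao alkynylation: the lithium acetylide opens the BF3-activated terminal epoxide at its CH2 carbon to give the homopropargylic alcohol.

**Step 9**
Reactants: 14 (5R)-1-{[tert-butyl(dimethyl)silyl]oxy}-5-pentyltrideca-2,6-diyn-9-ol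
Product: 15 (5R)-1-{[tert-butyl(dimethyl)silyl]oxy}-5-pentyltrideca-2,6-diyn-9-one
Conditions: DMP, CH2Cl2, 0 °C; crude ketone used at once
Reagents that add atoms: none
Why: Dess–Martin oxidation of the secondary homopropargylic alcohol gives the β,γ-alkynyl ketone under near-neutral conditions that should avoid the prototropic shift to the allenyl ketone.

**Step 10**
Reactants: 15 (5R)-1-{[tert-butyl(dimethyl)silyl]oxy}-5-pentyltrideca-2,6-diyn-9-one
Product: 16 tert-butyl{[(5R)-8-(2-butyl-1,3-dioxolan-2-yl)-5-pentylocta-2,6-diyn-1-yl]oxy}dimethylsilane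
Conditions: TMSOCH2CH2OTMS, TMSOTf (cat.), CH2Cl2, −78 to −20 °C; pyridine quench
Reagents that add atoms: 1,2-bis(trimethylsilyloxy)ethane, C[Si](C)(C)OCCO[Si](C)(C)C
Why: Noyori acetalisation runs at low temperature without Brønsted acid or base, so the ketone is masked before it can enolise and the primary TBS ether survives.

**Step 11**
Reactants: 16 tert-butyl{[(5R)-8-(2-butyl-1,3-dioxolan-2-yl)-5-pentylocta-2,6-diyn-1-yl]oxy}dimethylsilane
Product: 18 3-[(2R)-1-{4-[(tert-butyldimethylsilyloxy)methyl]-2,5-dioxo-2,5-dihydrofuran-3-yl}heptan-2-yl]-4-[(2-butyl-1,3-dioxolan-2-yl)methyl]furan-2,5-dione, via TMEDA-ligated bis(nickelalactone) 17 (not isolated)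
Conditions: Ni(cod)2 (2.5 equiv), TMEDA (5 equiv), CO2 (1 atm), THF, −20 °C to rt; then CO (1 atm), −40 °C to rt; cold aq. citric acid work-up (closed system, Ni(CO)4 scrubbed)
Reagents that add atoms: carbon dioxide, O=C=O; carbon monoxide, [C-]#[O+]
Why: Each triple bond binds (tmeda)Ni(0) and couples oxidatively with CO2 to a 1-oxa-2-nickelacyclopent-3-en-5-one (17); CO then inserts into the Ni–C(sp2) bond, which in the ring next to the stereocentre is the bond to the carbon carrying the heptan-2-yl group, so that this carbon gains its C(=O) neighbour, and C–O reductive elimination from the six-membered acyl nickel carboxylate closes the furan-2,5-dione and releases Ni(0) as its carbonyl. The closest known reaction type is the Hoberg sequence, stoichiometric Ni(0)/CO2 coupling of a dialkyl alkyne followed by carbonylation of the nickelalactone to the dialkylmaleic anhydride, used here twice in one flask. Both rings close in the same mode, a nickel-templated [2+2+1] assembly (alkyne + CO2 + CO) whose last bond forms by reductive elimination with ring contraction from six to five. No stereocentre is made; the cis relationship of the two carbonyls follows from syn addition across the triple bond inside the metallacycle, and the existing centre is a spectator because it is not part of an enolisable system until the ring exists. The step needs 1:1 alkyne/CO2 coupling at each triple bond and not alkyne–alkyne coupling, which the chelating diamine, the excess of nickel and the 1,5-spacing of the alkynes (a cocyclisation would have to form a four-membered ring) should secure, while regiochemistry is no issue because both orientations of CO2 uptake converge on the same anhydride. The cold acidic work-up removes TMEDA before it can deprotonate the γ-CH of the new anhydride.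

**Step 12**
Reactants: 18 3-[(2R)-1-{4-[(tert-butyldimethylsilyloxy)methyl]-2,5-dioxo-2,5-dihydrofuran-3-yl}heptan-2-yl]-4-[(2-butyl-1,3-dioxolan-2-yl)methyl]furan-2,5-dione
Product: 19 3-[(2R)-1-[4-(hydroxymethyl)-2,5-dioxo-2,5-dihydrofuran-3-yl]heptan-2-yl]-4-(2-oxohexyl)furan-2,5-dione (CNP0537712.2)
Conditions: 1 M aq. HCl/THF (1:2), rt
Reagents that add atoms: water, O
Why: Acid hydrolysis cleaves the dioxolane and the primary silyl ether in one operation; at this pH both dialkylmaleic anhydride rings stay closed, so the freed CH2OH should not lactonise and the stereocentre never meets base.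

**Compound list**
1 | but-2-yne-1,4-diol | OCC#CCO | starting material
2 | 4-{[tert-butyl(dimethyl)silyl]oxy}but-2-yn-1-ol | OCC#CCO[Si](C)(C)C(C)(C)C | intermediate
3 | [(4-bromobut-2-yn-1-yl)oxy](tert-butyl)dimethylsilane | BrCC#CCO[Si](C)(C)C(C)(C)C | intermediate
4 | (S)-4-benzyl-1,3-oxazolidin-2-one | O=C1N[C@@H](Cc2ccccc2)CO1 | starting material
5 | heptanoyl chloride | CCCCCCC(=O)Cl | starting material
6 | (S)-4-benzyl-3-heptanoyl-1,3-oxazolidin-2-one | CCCCCCC(=O)N1[C@@H](Cc2ccccc2)COC1=O | intermediate
7 | sodium (Z)-enolate of 6 | CCCCC/C=C(\[O-])N1[C@@H](Cc2ccccc2)COC1=O.[Na+] | intermediate (not isolated)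
8 | (4S)-4-benzyl-3-[(2R)-2-pentyl-6-{[tert-butyl(dimethyl)silyl]oxy}hex-4-ynoyl]-1,3-oxazolidin-2-one | CCCCC[C@H](CC#CCO[Si](C)(C)C(C)(C)C)C(=O)N1[C@@H](Cc2ccccc2)COC1=O | intermediate
9 | (2R)-2-pentyl-6-{[tert-butyl(dimethyl)silyl]oxy}hex-4-yn-1-ol | CCCCC[C@H](CC#CCO[Si](C)(C)C(C)(C)C)CO | intermediate
10 | (2R)-2-pentyl-6-{[tert-butyl(dimethyl)silyl]oxy}hex-4-ynal | CCCCC[C@H](CC#CCO[Si](C)(C)C(C)(C)C)C=O | intermediate
11 | tert-butyldimethyl{[(5R)-5-pentylhepta-2,6-diyn-1-yl]oxy}silane | CCCCC[C@H](CC#CCO[Si](C)(C)C(C)(C)C)C#C | intermediate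
12 | 1,2-epoxyhexane (2-butyloxirane, racemic) | CCCCC1CO1 | starting material
13 | lithium acetylide of 11 | CCCCC[C@H](CC#CCO[Si](C)(C)C(C)(C)C)C#[C-].[Li+] | intermediate (not isolated)
14 | (5R)-1-{[tert-butyl(dimethyl)silyl]oxy}-5-pentyltrideca-2,6-diyn-9-ol (both C9 epimers) | CCCCC[C@H](CC#CCO[Si](C)(C)C(C)(C)C)C#CCC(O)CCCC | intermediate
15 | (5R)-1-{[tert-butyl(dimethyl)silyl]oxy}-5-pentyltrideca-2,6-diyn-9-one | CCCCC[C@H](CC#CCO[Si](C)(C)C(C)(C)C)C#CCC(=O)CCCC | intermediate
16 | tert-butyl{[(5R)-8-(2-butyl-1,3-dioxolan-2-yl)-5-pentylocta-2,6-diyn-1-yl]oxy}dimethylsilane | CCCCC[C@H](CC#CCO[Si](C)(C)C(C)(C)C)C#CCC1(CCCC)OCCO1 | intermediate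
17 | TMEDA-ligated bis(1-oxa-2-nickelacyclopent-3-en-5-one) from 16 (one of the convergent regioisomers drawn) | CCCCC[C@H](CC1=C(CO[Si](C)(C)C(C)(C)C)C(=O)O[Ni-2]13[N+](C)(C)CC[N+]3(C)C)C1=C(CC2(CCCC)OCCO2)C(=O)O[Ni-2]14[N+](C)(C)CC[N+]4(C)C | intermediate (not isolated)
18 | 3-[(2R)-1-{4-[(tert-butyldimethylsilyloxy)methyl]-2,5-dioxo-2,5-dihydrofuran-3-yl}heptan-2-yl]-4-[(2-butyl-1,3-dioxolan-2-yl)methyl]furan-2,5-dione | CCCCC[C@H](CC1=C(CO[Si](C)(C)C(C)(C)C)C(=O)OC1=O)C1=C(CC2(CCCC)OCCO2)C(=O)OC1=O | intermediate
19 | 3-[(2R)-1-[4-(hydroxymethyl)-2,5-dioxo-2,5-dihydrofuran-3-yl]heptan-2-yl]-4-(2-oxohexyl)furan-2,5-dione | CCCCC[C@H](CC1=C(CO)C(=O)OC1=O)C1=C(CC(=O)CCCC)C(=O)OC1=O | target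

**Step count and risks**
Total: 12 steps. Longest linear sequence: 11 steps (1, 2, 4–12).

Most likely to fail:

1. Step 11. The two oxidative couplings may not both run to completion, because the triple bond flanked by the branched stereocentre and the acetal-bearing CH2 is hindered. Alkyne oligomerisation, or β-silyloxy elimination from the nickelalactone regioisomer with nickel on the silyloxymethyl-bearing carbon, may compete, and free diamine may enolise the new anhydride. The fallback sets out from 16 and uses a catalytic [2+2+1] of a different metal and partner. Ru3(CO)12-catalysed cocyclisation of both triple bonds with CO and 4-methylphenyl isocyanate (mesitylene, 130 °C) should give the bis(N-p-tolylmaleimide) F1. Brief KOH hydrolysis in aqueous MeOH/THF, then acidification to pH 2 at 0 °C, opens both imides and lets the dialkylmaleic acids close, which comes back to the route at 18.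

2. Step 10 (with step 9). The β,γ-alkynyl ketone may undergo a prototropic shift to the allenyl ketone, and on to a furan, during oxidation or acetalisation. The fallback sets out from 11 and never forms the free ketone. Lithium acetylide 13 is quenched with paraformaldehyde to give the propargylic alcohol F2, and Appel bromination gives the propargylic bromide F3. 2-Butyl-1,3-dithiane F4 (from pentanal and propane-1,3-dithiol, BF3·OEt2) is lithiated to 2-butyl-2-lithio-1,3-dithiane F5 and alkylated with F3 to give the dithioacetal F6. Exchange with PhI(OCOCF3)2 and ethylene glycol in MeCN converts the dithiane directly into the dioxolane, which comes back to the route at 16.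

3. Step 7. Base-mediated enolisation of the α-branched aldehyde before homologation would erode the enantiomeric purity. The fallback sets out from 10 and avoids base while the aldehyde is present. Corey–Fuchs olefination (CBr4, PPh3, Zn, CH2Cl2, 0 °C) gives the 1,1-dibromoalkene F7. n-BuLi (2.1 equiv, THF, −78 °C) converts F7 directly into the lithium acetylide, which comes back to the route at 13 and is carried into the epoxide opening of step 8.

**Further compounds**
F1 | step 11 | 3-[(2R)-1-{4-[(tert-butyldimethylsilyloxy)methyl]-1-(4-methylphenyl)-2,5-dioxo-2,5-dihydro-1H-pyrrol-3-yl}heptan-2-yl]-4-[(2-butyl-1,3-dioxolan-2-yl)methyl]-1-(4-methylphenyl)-1H-pyrrole-2,5-dione | CCCCC[C@H](CC1=C(CO[Si](C)(C)C(C)(C)C)C(=O)N(c2ccc(C)cc2)C1=O)C1=C(CC2(CCCC)OCCO2)C(=O)N(c2ccc(C)cc2)C1=O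
F2 | step 10 | (4R)-4-pentyl-8-{[tert-butyl(dimethyl)silyl]oxy}octa-2,6-diyn-1-ol | CCCCC[C@H](CC#CCO[Si](C)(C)C(C)(C)C)C#CCO
F3 | step 10 | {[(5R)-8-bromo-5-pentylocta-2,6-diyn-1-yl]oxy}(tert-butyl)dimethylsilane | CCCCC[C@H](CC#CCO[Si](C)(C)C(C)(C)C)C#CCBr
F4 | step 10 | 2-butyl-1,3-dithiane | CCCCC1SCCCS1
F5 | step 10 | 2-butyl-2-lithio-1,3-dithiane (not isolated) | CCCC[C-]1SCCCS1.[Li+]
F6 | step 10 | tert-butyl{[(5R)-8-(2-butyl-1,3-dithian-2-yl)-5-pentylocta-2,6-diyn-1-yl]oxy}dimethylsilane | CCCCC[C@H](CC#CCO[Si](C)(C)C(C)(C)C)C#CCC1(CCCC)SCCCS1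
F7 | step 7 | {[(5R)-7,7-dibromo-5-pentylhept-6-en-2-yn-1-yl]oxy}(tert-butyl)dimethylsilane | CCCCC[C@H](CC#CCO[Si](C)(C)C(C)(C)C)C=C(Br)Br
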